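**Plan**
- Retrosynthesis: the C6–C(quaternary) bond of the 1,1-dimethylallyl group is traced back to a 5-O-prenyl ether (aromatic Claisen). Ring C is then cut at C3–C4 and at O1–C8a, giving a ring A acyl-anion equivalent with fluorine at C8a and a terminal aryl epoxide that carries ring B.
- Enabling feature: O1–C2–C3 of ring C is an opened oxirane (O1 and C3 are both attached to C2), and C4 is an acyl carbon on C4a. C8a lies meta to both O5 and O7 of ring A, so a C8a–F bond can undergo SNAr while C4 is still masked.
- Forward order: ring A dithiane (three steps) and ring B epoxide (three steps) are joined, and ring C is closed in the same flask. C4 is then unmasked, the prenyl group is shifted from O5 to C6, and all MOM groups are removed.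
- Stereochemistry: C2 is the only stereocentre. It is set by asymmetric transfer hydrogenation of a chloroketone and carried through the epoxide, and its C–O bond is never broken afterwards.

Key step: step 7

Remark: flavanone numbering (O1, C2 … C8a; rings A, B, C) is used for all intermediates. Compounds 1, 4 and 7 are taken as commercial.

**Step 1**
Reactants: 1 2,6-difluoro-4-hydroxybenzaldehyde
Product: 2 4-(1,3-dithian-2-yl)-3,5-difluorophenol
Conditions: HS(CH2)3SH (1.1 equiv), BF3·OEt2 (20 mol %), CH2Cl2, 0 °C → rt
Reagents that add atoms: propane-1,3-dithiol SCCCS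
Why: Lewis-acid-catalysed dithioacetalisation of an aromatic aldehyde, placed first because no acid-labile group is present yet and the formyl group flanked by two fluorines is a good electrophile.

**Step 2**
Reactants: 2 4-(1,3-dithian-2-yl)-3,5-difluorophenol
Product: 3 2-[2,6-difluoro-4-(methoxymethoxy)phenyl]-1,3-dithiane
Conditions: MOMCl (1.2 equiv), iPr2NEt (1.5 equiv), CH2Cl2, 0 °C → rt
Reagents that add atoms: chloromethyl methyl ether (MOMCl) COCCl
Why: Williamson-type O-alkylation (MOM protection) of an acidic phenol under amine base, which leaves the thioacetal untouched and removes the phenoxide that would shut down the later SNAr steps.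

**Step 3**
Reactants: 3 2-[2,6-difluoro-4-(methoxymethoxy)phenyl]-1,3-dithiane; 4 3-methylbut-2-en-1-ol (prenyl alcohol)
Product: 6 2-[2-fluoro-4-(methoxymethoxy)-6-(3-methylbut-2-enyloxy)phenyl]-1,3-dithiane, via potassium prenoxide 5 (not isolated)
Conditions: 4 (1.2 equiv), KOt-Bu (1.1 equiv), DMF, 0 → 80 °C
Reagents that add atoms: none
Why: SNAr (addition–elimination) of a primary alkoxide on a 1,3-difluoro-5-alkoxybenzene, a known substitution of meta-activated fluoroarenes; the two C–F carbons are equivalent and the first alkoxy group lowers the reactivity of the remaining C–F bond, so the reaction should stop at monosubstitution and thereby tell O5 from O7 without selective protection.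

**Step 4**
Reactants: 7 2-chloro-1-(3,4-dihydroxyphenyl)ethan-1-one
Product: 8 1-[3,4-bis(methoxymethoxy)phenyl]-2-chloroethan-1-one
Conditions: MOMCl (3 equiv), iPr2NEt (3.5 equiv), CH2Cl2, 0 °C → rt
Reagents that add atoms: chloromethyl methyl ether (MOMCl) COCCl
Why: MOM protection of the catechol with a hindered amine base, in which the far more reactive MOMCl should outrun alkylation of the phenols by the chloroketone.

**Step 5**
Reactants: 8 1-[3,4-bis(methoxymethoxy)phenyl]-2-chloroethan-1-one
Product: 9 (1R)-1-[3,4-bis(methoxymethoxy)phenyl]-2-chloroethan-1-ol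
Conditions: RuCl[(S,S)-TsDPEN](p-cymene) (0.5 mol %), HCO2H–Et3N (5:2), EtOAc, 25 °C
Reagents that add atoms: none
Why: Noyori-type asymmetric transfer hydrogenation of an α-chloro aryl ketone, in which the (S,S)-TsDPEN ligand directs hydride to the face that gives the (R)-chlorohydrin (the sense established for 2-chloroacetophenones) and so sets the only stereocentre of the target.

**Step 6**
Reactants: 9 (1R)-1-[3,4-bis(methoxymethoxy)phenyl]-2-chloroethan-1-ol
Product: 10 (2R)-2-[3,4-bis(methoxymethoxy)phenyl]oxirane
Conditions: NaH (1.1 equiv), THF, 0 °C → rt; filtration, used without chromatography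
Reagents that add atoms: none
Why: intramolecular Williamson reaction (3-exo-tet) of the chlorohydrin alkoxide, which leaves the C–O bond at the stereocentre untouched (retention), while the aprotic medium spares the solvolysis-prone electron-rich styrene oxide.

**Step 7**
Reactants: 6 2-[2-fluoro-4-(methoxymethoxy)-6-(3-methylbut-2-enyloxy)phenyl]-1,3-dithiane; 10 (2R)-2-[3,4-bis(methoxymethoxy)phenyl]oxirane
Product: 13 (2S)-2-[3,4-bis(methoxymethoxy)phenyl]-7-(methoxymethoxy)-5-(3-methylbut-2-enyloxy)spiro[chromane-4,2'-[1,3]dithiane], via lithiated dithiane 11 (not isolated), via lithium alkoxide 12 (not isolated)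
Conditions: 6, n-BuLi (1.05 equiv), THF, −78 → −40 °C; 10 (1.1 equiv), −40 °C → rt; then DMPU, 65 °C
Reagents that add atoms: none
Why: Proposed new method: one negative charge is relayed through the molecule, since the Corey–Seebach carbanion at C4 opens the epoxide by SN2 attack at its unsubstituted CH2 (bond C3–C4), and the liberated C2 alkoxide, stripped of lithium by DMPU, then adds to the C8a–F carbon of ring A and expels fluoride as insoluble LiF (bond O1–C8a). The closest known reaction types are the opening of styrene oxides by 2-aryl-2-lithio-1,3-dithianes and the intramolecular SNAr cyclisation of 3-(2-fluoroaryl)propan-1-olates to chromans, and what is new is their coupling in one flask on a fluoroarene that has no carbonyl activation. Ring C closes in a 6-exo-trig addition–elimination mode, which should be feasible because O5 and O7 stand meta to C8a and therefore stabilise the anionic sigma complex inductively without donating into C4a, C6 and C8, the carbons that carry the charge. No stereocentre is created, because C2 keeps the C–O bond of epoxide 10 throughout, so the configuration is retained and only the descriptor changes from R to S through the CIP ranking. The step needs attack at CH2 rather than at the benzylic carbon (secured by the bulk of the tertiary carbanion and the absence of a strong Lewis acid), displacement of fluoride rather than of the prenyloxy group at the other ortho carbon (secured by the much greater SNAr lability of C–F), and deprotonation of the dithiane C–H rather than of a ring C–H (secured by its higher acidity and the low temperature). Because C4 stays a thioketal while the alkoxide is alive, retro-aldol cleavage, E1cB loss to a chalcone and hence racemisation have no pathway.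

**Step 8**
Reactants: 13 (2S)-spiro[chromane-4,2'-[1,3]dithiane] from step 7
Product: 14 (2S)-2-[3,4-bis(methoxymethoxy)phenyl]-7-(methoxymethoxy)-5-(3-methylbut-2-enyloxy)chroman-4-one
Conditions: MeI (10 equiv), CaCO3 (5 equiv), MeCN–H2O (9:1), 45 °C
Reagents that add atoms: water O
Why: alkylative hydrolysis of a thioketal (S-methylation, thionium ion, capture by water) under carbonate buffer; MeI is neither an oxidant nor an alkene electrophile, so the prenyl ether and the MOM acetals should survive, and the near-neutral medium should not open ring C, so C2 is kept.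

**Step 9**
Reactants: 14 (2S)-2-[3,4-bis(methoxymethoxy)phenyl]-7-(methoxymethoxy)-5-(3-methylbut-2-enyloxy)chroman-4-one
Product: 16 (2S)-2-[3,4-bis(methoxymethoxy)phenyl]-5-hydroxy-7-(methoxymethoxy)-6-(2-methylbut-3-en-2-yl)chroman-4-one, via C6-H dienone 15 (not isolated)
Conditions: Eu(fod)3 [tris(6,6,7,7,8,8,8-heptafluoro-2,2-dimethyloctane-3,5-dionato)europium] (10 mol %), toluene, 80 °C, stopped at full conversion
Reagents that add atoms: none
Why: Lewis-acid-catalysed aromatic Claisen rearrangement ([3,3]-sigmatropic), closely precedented for 5-O-prenylflavanones: europium chelated between O5 and the C4 carbonyl lowers the barrier, C4a is blocked so the allyl terminus can reach only C6 with allylic inversion (hence the 1,1-dimethylallyl group), tautomerisation of dienone 15 to the hydrogen-bonded 5-phenol ends the sequence, and C2 is not involved.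

**Step 10**
Reactants: 16 (2S)-2-[3,4-bis(methoxymethoxy)phenyl]-5-hydroxy-7-(methoxymethoxy)-6-(2-methylbut-3-en-2-yl)chroman-4-one
Product: 17 (2S)-2-(3,4-dihydroxyphenyl)-5,7-dihydroxy-6-(2-methylbut-3-en-2-yl)chroman-4-one (target)
Conditions: HCl (1.25 M in MeOH), 40 °C
Reagents that add atoms: none
Why: acid-catalysed acetal exchange (MOM methanolysis), the usual last step for enantioenriched flavanones; the vinyl group on a quaternary carbon could only give a secondary cation and should react far more slowly than the acetals, and C2 racemises through base-induced opening to the chalcone, which acid does not promote.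

**Compound list**
1 | 2,6-difluoro-4-hydroxybenzaldehyde | O=Cc1c(F)cc(O)cc1F | starting material
2 | 4-(1,3-dithian-2-yl)-3,5-difluorophenol | Oc1cc(F)c(C2SCCCS2)c(F)c1 | intermediate
3 | 2-[2,6-difluoro-4-(methoxymethoxy)phenyl]-1,3-dithiane | COCOc1cc(F)c(C2SCCCS2)c(F)c1 | intermediate
4 | 3-methylbut-2-en-1-ol (prenyl alcohol) | CC(C)=CCO | starting material
5 | potassium 3-methylbut-2-en-1-olate | CC(C)=CC[O-].[K+] | intermediate
6 | 2-[2-fluoro-4-(methoxymethoxy)-6-(3-methylbut-2-enyloxy)phenyl]-1,3-dithiane | COCOc1cc(F)c(C2SCCCS2)c(OCC=C(C)C)c1 | intermediate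
7 | 2-chloro-1-(3,4-dihydroxyphenyl)ethan-1-one | O=C(CCl)c1ccc(O)c(O)c1 | starting material
8 | 1-[3,4-bis(methoxymethoxy)phenyl]-2-chloroethan-1-one | COCOc1ccc(C(=O)CCl)cc1OCOC | intermediate
9 | (1R)-1-[3,4-bis(methoxymethoxy)phenyl]-2-chloroethan-1-ol | ClC[C@@H](c1ccc(OCOC)c(OCOC)c1)O | intermediate
10 | (2R)-2-[3,4-bis(methoxymethoxy)phenyl]oxirane | C1[C@@H](c2ccc(OCOC)c(OCOC)c2)O1 | intermediate
11 | 2-lithio derivative of 6 (lithium on the dithiane C2) | [Li]C1(SCCCS1)c1c(F)cc(OCOC)cc1OCC=C(C)C | intermediate
12 | lithium (1S)-1-[3,4-bis(methoxymethoxy)phenyl]-2-{2-[2-fluoro-4-(methoxymethoxy)-6-(3-methylbut-2-enyloxy)phenyl]-1,3-dithian-2-yl}ethan-1-olate | COCOc1cc(F)c(C2(C[C@@H](c3ccc(OCOC)c(OCOC)c3)[O-])SCCCS2)c(OCC=C(C)C)c1.[Li+] | intermediate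
13 | (2S)-2-[3,4-bis(methoxymethoxy)phenyl]-7-(methoxymethoxy)-5-(3-methylbut-2-enyloxy)spiro[chromane-4,2'-[1,3]dithiane] | COCOc1cc2c(c(OCC=C(C)C)c1)C1(SCCCS1)C[C@@H](c1ccc(OCOC)c(OCOC)c1)O2 | intermediate
14 | (2S)-2-[3,4-bis(methoxymethoxy)phenyl]-7-(methoxymethoxy)-5-(3-methylbut-2-enyloxy)chroman-4-one | COCOc1cc2c(c(OCC=C(C)C)c1)C(=O)C[C@@H](c1ccc(OCOC)c(OCOC)c1)O2 | intermediate
15 | ring A dienone tautomer of 16 (C5 ketone, sp3 C6 bearing H and the 1,1-dimethylallyl group, configuration at C6 not defined) | C=CC(C)(C)C1C(OCOC)=CC2=C(C1=O)C(=O)C[C@@H](c1ccc(OCOC)c(OCOC)c1)O2 | intermediate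
16 | (2S)-2-[3,4-bis(methoxymethoxy)phenyl]-5-hydroxy-7-(methoxymethoxy)-6-(2-methylbut-3-en-2-yl)chroman-4-one | C=CC(C)(C)c1c(OCOC)cc2c(c1O)C(=O)C[C@@H](c1ccc(OCOC)c(OCOC)c1)O2 | intermediate
17 | (2S)-2-(3,4-dihydroxyphenyl)-5,7-dihydroxy-6-(2-methylbut-3-en-2-yl)chroman-4-one | C=CC(C)(C)c1c(O)cc2c(c1O)C(=O)C[C@@H](c1ccc(O)c(O)c1)O2 | target

Total step count: 10. Longest linear sequence: 7 (steps 1, 2, 3, 7, 8, 9, 10; the ring B branch 4, 5, 6, 7, 8, 9, 10 is equally long).

**Steps most likely to fail**

Step 7. Ring A may be metalated next to fluorine, with premature loss of LiF, or the lithium alkoxide may displace fluoride too slowly.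
- The fallback sets out from 6 and 10 and comes back at 13. It cuts the relay into two known operations.
- The Corey–Seebach opening is quenched with aqueous NH4Cl at room temperature, and the (1S)-alcohol F1 is isolated.
- The dithiane carbon of F1 no longer bears hydrogen. F1 is treated with LiTMP (3 equiv, THF, −78 °C → rt), which deprotonates the hydroxyl group and lithiates C8 between F and OMOM.
- Loss of LiF gives the aryne alkoxide F2, and the tethered alkoxide adds to C8a. This is the classical elimination–addition (benzyne) cyclisation to chromans, and the inductive effect of O7 directs the nucleophile to the same carbon as the tether does.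
- Protonation on work-up gives 13.

Step 9. Regiocontrol may be lost through a following Cope shift of the allyl group from C6 to C8, or C2 may partly racemise through Lewis-acid-assisted opening of ring C.
- The fallback sets out from 13 and comes back at 16. It moves the rearrangement in front of the unmasking.
- Compound 13 is heated without catalyst in N,N-diethylaniline (about 170 °C). The basic solvent tautomerises the dienone at once, and ring C, which has no carbonyl group, cannot open. This gives the spiro-dithiane phenol F3.
- Alkylative hydrolysis (MeI, CaCO3, aqueous MeCN) then delivers 16.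

Step 3. Substitution may be slow on a ring without an acceptor group, the base may induce 1,4-elimination of the prenyl ether already formed, or the dithiane C–H may be partly deprotonated.
- The fallback sets out from 1 and comes back at 6. It inverts the order of masking and substitution.
- MOMCl/iPr2NEt gives the MOM-protected difluoroaldehyde F4. Its formyl group activates both ortho C–F bonds, so potassium prenoxide substitutes one of them at 0 °C to rt and gives the prenyloxy aldehyde F5.
- F5 is thioacetalised under aprotic conditions with 1,3-bis(trimethylsilylthio)propane and catalytic ZnI2 (Et2O, 0 °C) to give 6.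

**Further compounds**
F1 | step 7 | (1S)-1-[3,4-bis(methoxymethoxy)phenyl]-2-{2-[2-fluoro-4-(methoxymethoxy)-6-(3-methylbut-2-enyloxy)phenyl]-1,3-dithian-2-yl}ethan-1-ol | COCOc1cc(F)c(C2(C[C@@H](c3ccc(OCOC)c(OCOC)c3)O)SCCCS2)c(OCC=C(C)C)c1
F2 | step 7 | lithium alkoxide of the C8–C8a aryne derived from F1 | COCOC1=CC(OCC=C(C)C)=C(C2(C[C@@H](c3ccc(OCOC)c(OCOC)c3)[O-])SCCCS2)C#C1.[Li+]
F3 | step 9 | (2S)-2-[3,4-bis(methoxymethoxy)phenyl]-7-(methoxymethoxy)-6-(2-methylbut-3-en-2-yl)spiro[chromane-4,2'-[1,3]dithian]-5-ol | C=CC(C)(C)c1c(OCOC)cc2c(c1O)C1(SCCCS1)C[C@@H](c1ccc(OCOC)c(OCOC)c1)O2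
F4 | step 3 | 2,6-difluoro-4-(methoxymethoxy)benzaldehyde | COCOc1cc(F)c(C=O)c(F)c1
F5 | step 3 | 2-fluoro-4-(methoxymethoxy)-6-(3-methylbut-2-enyloxy)benzaldehyde | COCOc1cc(F)c(C=O)c(OCC=C(C)C)c1
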